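## Structural features

The target is a chalcone whose ring A is a fully oxygenated phloroglucinol nucleus. C4 carries a free hydroxyl, C6 a methoxy group, and C7a the ether oxygen O1 of a fused 2,3-dihydrofuran (ring C). C7 lies between C7a and C6 and carries the (E)-4-hydroxycinnamoyl unit, so the ketone is flanked by two ether oxygens and has no free ortho hydroxyl. The only stereocentre is C2 (S), an ether carbon that bears a 2-hydroxypropan-2-yl group and sits next to the benzylic methylene C3; it has no stereogenic neighbour in the target. Fragile elements are the enone (conjugate addition, E/Z isomerisation, strong base), the two phenols (oxidation), the tertiary alcohol next to C2 (acid favours ring expansion to a chromanol), and the C3–C2–O1 array, where a carbanion at C3 would expel O1 and erase C2. The real difficulties are telling apart the three oxygens of ring A, placing the acyl group on C7 and not on C5, and creating an isolated stereocentre. The key step exploits the C2–H bond, which is alpha to O1 and lies 1,5 to C3: a carbene on C3, held on C3a, can enter that bond, which forms C2–C3, closes ring C and sets C2 under catalyst control.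

## Logic of the disconnections

25 goes back to 24 by cutting three O–Si bonds. All three hydroxyls are masked as silyl ethers so that one fluoride treatment ends the synthesis. The gain is that no acidic O–H is present during the organolithium chemistry. The demand is a buffered fluoride source, so that the enone never meets a free phenoxide in strongly basic medium.

24 goes back to 18 and 21 by cutting the C7–C(=O) bond. C7–H is the only ring hydrogen flanked by two coordinating ether oxygens (O1 and the methoxy group), while C5–H is shielded by the bulky silyl ether on O4. The gain is that the whole enone half is carried by 21, itself cut at its C=C bond into 19 and 20. The demand is site-selective lithiation and clean 1,2-acyl transfer.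

18 goes back through 16 to 15 by re-attaching a carboxyl group to C3 (cutting C3–H in the retro sense) and then its ester C–O bond. The carboxyl group exists only to make the carbene of the key step. The demand is removal without base: the ester is cleaved reductively and the acid is removed as a radical through 17, so that no enolate at C3 can expel O1.

15 goes back to 14 by cutting C2–C3. This single cut opens ring C and removes both stereocentres, leaving an achiral aryldiazoacetate with an ether side chain. The demands on 14 are met as follows: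
- exactly one C–H donor sits in 1,5 reach of the carbene;
- O4 carries a silyl group, which has no C–H on the atom bound to oxygen, survives steps 9 to 13 unchanged, blocks C5 later, and needs no exchange; an acyl group there would need exchanging before the lithiation and would offer its carbonyl oxygen to the carbene;
- the ester is the trichloroethyl ester, whose CH2 is deactivated against insertion into the ester alkyl group and which is cleaved without base;
- the tertiary alcohol is silylated.

14 goes back through 13 and 12 to 10 and 11 by cutting the C=N2 bond, one O–Si bond and the ester C–O bond. The order matters: the activated ester is made only after O1 is alkylated, because a free phenoxide ortho to that ester would re-close to the lactone and expel the alkoxide of 11.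

10 goes back to 7 and 8 by cutting the O1–CH2 bond and re-closing the lactone. The epoxide 8 delivers the whole side chain in one step. The demand is that the phenoxide attacks the CH2 of 8 while the acid is present as a carboxylate (9), which cannot lactonise, and that the aryl silyl ether survives.

7 goes back through 6 and 5 to 2 and 3, and 2 to 1. The cuts are one O–Si bond, the lactone C–O bond (with the two acetal ethers and the benzylic C–O bond restored), and the aryl–carbon bond between the two acetal-bearing carbons. Metalation between two chelating acetal ethers puts the two-carbon unit on the right carbon with certainty. Lactonisation of one of two equivalent phenols is what tells O1 and O4 apart. 3, 8, 11, 19 and 20 are purchased.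

## Other disconnections considered

**Alternative 1:**
- **Cut:** through ring A. C7a–C3a and C4–C5 are unmade as a ketene–alkyne cycloaddition and C7–C7a as a 6-pi electrocyclisation, leading to 3-methoxycyclobut-2-en-1-one A1 and the chiral silyl ynol ether A2, which already holds the stereocentre as a dioxolane.
- **Forward key step:** heating A1 with A2 would open the cyclobutenone to a vinylketene, add it to the alkyne, reopen the new cyclobutenone and close the dienylketene to the phenol A3.
- **In favour:** the three ring-A oxygens emerge differentiated by construction (free OH on C7a, silyl ether on C4, methyl ether on C6). The stereocentre comes from a building block of dependable enantiopurity. The cascade is thermal and neutral.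
- **Against:** A1 and A2 are sensitive and need several steps each. Ring C must still be closed by an invertive displacement at a secondary carbinol next to a tertiary alcohol, where epoxide formation can intervene. C7 is still unsubstituted.
- **Comparison:** on structure it is better than the chosen plan at differentiating the phenols and at least equal in stereochemical certainty. On mechanism, a pericyclic cascade is more predictable than carbene insertion into a hindered CH2, but the later substitution adds a risk the chosen plan lacks. On the C7 acylation the two are equal. On step economy they are about equal, since A3 would meet the chosen route at 18 only after acetonide removal, ring closure and silylation.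

**Alternative 2:**
- **Cut:** C7–C7a, as an intramolecular Claisen condensation. Ring A is unfolded into the acyl lactone A4, a masked tetraketide whose lactone oxygen sits on the future C2.
- **Forward key step:** double deprotonation of A4 would give a carbanion at C7 that attacks the lactone carbonyl, expels the secondary alkoxide and, after enolisation, gives the chalcone A5.
- **In favour:** the cinnamoyl group is on C7 from the outset, which is better than the late metalation of the chosen plan. The oxygenation pattern of ring A is unambiguous. The stereocentre is carried in, not made.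
- **Against:** A4 holds an enone, a beta-methoxy enone and a 1,3-dicarbonyl unit, so its dianion has other aldol, Michael and pyranone pathways open. A5 has two free phenols flanking the side chain, and the closure of ring C must use the chelated, less reactive one on C7a; the more reactive one on C4 would give the linear isomer. The closure must also invert a hindered carbinol.
- **Comparison:** on structure it is better at C7 and worse at the O1/O4 choice, which the chosen plan settles early. On mechanism the folding step is less controlled than a catalyst-directed insertion. On step economy it is at best equal, because A4 is long to assemble.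

**Alternative 3:**
- **Cut:** O1–C2. The natural chalcone xanthohumol A6 is protected as its bis(methoxymethyl) ether A7.
- **Forward key step:** a chiral dioxirane, formed from a fructose-derived ketone catalyst and KHSO5, would epoxidise the prenyl alkene to the (R)-epoxide A8. On basification the C7a phenoxide would open it 5-exo at the secondary carbon with inversion to give A9, and mild acid would then give 25.
- **In favour:** every carbon is in place from the start. The only free phenol is the one that must close the ring, so the angular isomer is built in. Dioxirane epoxidation of trisubstituted alkenes is a dependable source of enantiopurity.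
- **Against:** the phenoxide needed for ring closure can also add to the enone and give the flavanone. The oxidant meets an electron-rich free phenol. Any acid diverts the epoxide to 6-endo opening.
- **Comparison:** on step economy it is clearly better than the chosen plan (about four steps from A6). On stereocontrol it is at least equal and probably better. On regiochemistry it is equal. On chemoselectivity the chosen plan is better, because the enone is introduced only after ring C exists.

Key step: step 9

Assumption: the Rh2(PTTL)4 enantiomer used in step 9 is taken to be the one that selects the C–H bond leading to (2S).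

Remark on the chemistry: in 14 the methoxy group is para to the carbene-bearing carbon and so out of reach, and the carbene enters a C–H bond of the O–CH2 group while the C–O bond stays intact.

## Route

Step 1
Reactants: 1 5-methoxybenzene-1,3-diol (5-methoxyresorcinol)
Product: 2 1-methoxy-3,5-bis(methoxymethoxy)benzene
Conditions: MOMCl, i-Pr2NEt, CH2Cl2, 0 °C → rt
Reagents that add atoms: chloromethyl methyl ether, COCCl
Why: O-alkylation of both phenols (Williamson type) with the alpha-chloro ether; the acetal ethers are the strongest oxygen-based directing groups for the next step and are needed only until step 3.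

Step 2
Reactants: 2 1-methoxy-3,5-bis(methoxymethoxy)benzene; 3 ethyl glyoxylate (freshly distilled)
Product: 5 ethyl 2-hydroxy-2-[4-methoxy-2,6-bis(methoxymethoxy)phenyl]acetate (racemic), via aryllithium 4 (not isolated)
Conditions: n-BuLi, THF, 0 °C; then 3, −78 °C; AcOH quench
Reagents that add atoms: none
Why: Directed ortho-metalation: the position between the two chelating acetal ethers is deprotonated in preference to the positions with only one such neighbour, and the aryllithium adds to the aldehyde of 3 faster than to its ester. The new carbinol centre is racemic and is removed in step 3.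

Step 3
Reactants: 5 ethyl 2-hydroxy-2-[4-methoxy-2,6-bis(methoxymethoxy)phenyl]acetate
Product: 6 4-hydroxy-6-methoxy-1-benzofuran-2(3H)-one
Conditions: Et3SiH, TFA, CH2Cl2, 0 °C → rt; then TsOH (cat.), PhMe, 80 °C
Reagents that add atoms: none
Why: Ionic hydrogenation: the benzylic alcohol, stabilised by three ortho/para oxygens, ionises in TFA and takes hydride from the silane, which also traps the methoxymethyl cations released from both acetals. One of the two equivalent phenols then lactonises onto the ester, which differentiates the two oxygens for the rest of the route.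

Step 4
Reactants: 6 4-hydroxy-6-methoxy-1-benzofuran-2(3H)-one
Product: 7 6-methoxy-4-(triisopropylsilyloxy)-1-benzofuran-2(3H)-one
Conditions: TIPSOTf, 2,6-lutidine, CH2Cl2, −78 → 0 °C
Reagents that add atoms: triisopropylsilyl trifluoromethanesulfonate, CC(C)[Si](OS(=O)(=O)C(F)(F)F)(C(C)C)C(C)C
Why: O-silylation of the only free phenol; the hindered, non-nucleophilic base avoids acyl transfer from the aryl lactone and enolisation of its acidic CH2.

Step 5
Reactants: 7 6-methoxy-4-(triisopropylsilyloxy)-1-benzofuran-2(3H)-one; 8 2,2-dimethyloxirane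
Product: 10 2-[2-(2-hydroxy-2-methylpropoxy)-4-methoxy-6-(triisopropylsilyloxy)phenyl]acetic acid, via lithium hydroxyarylacetate 9 (not isolated)
Conditions: LiOH·H2O (1.05 equiv), THF–H2O, 0 °C; evaporate; 8, K2CO3 (cat.), DMF, 65 °C, sealed tube; aq. HCl to pH 3, 0 °C
Reagents that add atoms: lithium hydroxide, [Li+].[OH-]
Why: Saponification of the activated aryl lactone frees the second phenol next to a carboxylate that cannot re-lactonise; base-catalysed SN2 opening of the epoxide by the phenoxide at the unsubstituted CH2 then gives the aryl ether and the tertiary alcohol. The hydroxide is consumed at 0 °C before heating, which should spare the aryl silyl ether.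

Step 6
Reactants: 10 2-[2-(2-hydroxy-2-methylpropoxy)-4-methoxy-6-(triisopropylsilyloxy)phenyl]acetic acid; 11 2,2,2-trichloroethanol
Product: 12 2,2,2-trichloroethyl 2-[2-(2-hydroxy-2-methylpropoxy)-4-methoxy-6-(triisopropylsilyloxy)phenyl]acetate
Conditions: DCC, DMAP (cat.), CH2Cl2, 0 °C → rt
Reagents that add atoms: none
Why: Steglich esterification with the primary alcohol 11; the tertiary alcohol is too hindered to compete. The activated ester is made only now, when no ortho phenol is left to displace trichloroethoxide and re-form the lactone.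

Step 7
Reactants: 12 2,2,2-trichloroethyl 2-[2-(2-hydroxy-2-methylpropoxy)-4-methoxy-6-(triisopropylsilyloxy)phenyl]acetate
Product: 13 2,2,2-trichloroethyl 2-[4-methoxy-2-(2-methyl-2-triethylsilyloxypropoxy)-6-(triisopropylsilyloxy)phenyl]acetate
Conditions: TESOTf, 2,6-lutidine, CH2Cl2, −78 → 0 °C
Reagents that add atoms: triethylsilyl trifluoromethanesulfonate, CC[Si](CC)(CC)OS(=O)(=O)C(F)(F)F
Why: Silylation of the tertiary alcohol with a silyl triflate; this removes the O–H bond that a carbene would attack before any C–H bond.

Step 8
Reactants: 13 2,2,2-trichloroethyl 2-[4-methoxy-2-(2-methyl-2-triethylsilyloxypropoxy)-6-(triisopropylsilyloxy)phenyl]acetate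
Product: 14 2,2,2-trichloroethyl 2-diazo-2-[4-methoxy-2-(2-methyl-2-triethylsilyloxypropoxy)-6-(triisopropylsilyloxy)phenyl]acetate
Conditions: p-ABSA, DBU, MeCN, 0 °C → rt
Reagents that add atoms: 4-acetamidobenzenesulfonyl azide, CC(=O)Nc1ccc(cc1)S(=O)(=O)N=[N+]=[N-]
Why: Regitz diazo transfer: the amidine base deprotonates the arylacetate, made more acidic by the trichloroethyl ester, and the enolate takes N2 from the sulfonyl azide.

Step 9
Reactants: 14 2,2,2-trichloroethyl 2-diazo-2-[4-methoxy-2-(2-methyl-2-triethylsilyloxypropoxy)-6-(triisopropylsilyloxy)phenyl]acetate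
Product: 15 2,2,2-trichloroethyl (2S,3R)-6-methoxy-2-[2-(triethylsilyloxy)propan-2-yl]-4-(triisopropylsilyloxy)-2,3-dihydro-1-benzofuran-3-carboxylate (2,3-cis)
Conditions: Rh2(PTTL)4 (1 mol %, enantiomer giving the 2S,3R ester), PhMe, −40 → 0 °C, slow addition of 14
Reagents that add atoms: none
Why: The dirhodium tetracarboxylate Rh2(PTTL)4 (tetrakis[N-phthaloyl-tert-leucinate]) displaces N2 from 14 and gives a rhodium-bound donor/acceptor carbene at the future C3. The carbene carbon enters one C–H bond of the O–CH2 group through a concerted but asynchronous three-centre transition state, forming C2–C3 and moving that hydrogen to C3. The closest known reaction type is the dirhodium-carboxylate-catalysed enantioselective intramolecular 1,5 C–H insertion of ortho-alkoxy aryldiazoacetates to cis-2-substituted 2,3-dihydrobenzofuran-3-carboxylates. Ring C closes by 1,5 insertion, through a five-membered array of the carbene carbon, C3a, C7a, O1 and C2. C2 is set by the catalyst, whose phthalimido walls let only one of the two enantiotopic hydrogens reach the carbene; C3 follows as cis, and this centre is removed in step 11. Site selectivity rests on the substrate: the O–CH2 group is the only C–H donor in 1,5 reach and is activated by the ether oxygen, the other ortho oxygen carries silicon, the methoxy group is para, the triethylsilyl ether is remote, and the ester CH2 is deactivated by the CCl3 group against beta-lactone formation. Slow addition keeps the diazo concentration low so that carbene dimerisation should not compete.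

Step 10
Reactants: 15 2,2,2-trichloroethyl (2S,3R)-6-methoxy-2-[2-(triethylsilyloxy)propan-2-yl]-4-(triisopropylsilyloxy)-2,3-dihydro-1-benzofuran-3-carboxylate
Product: 16 (2S,3R)-6-methoxy-2-[2-(triethylsilyloxy)propan-2-yl]-4-(triisopropylsilyloxy)-2,3-dihydro-1-benzofuran-3-carboxylic acid
Conditions: Zn dust, AcOH, THF, 0 °C → rt
Reagents that add atoms: none
Why: Reductive fragmentation of the trichloroethyl ester (two-electron reduction of a C–Cl bond with loss of 1,1-dichloroethene); no base is present, so no enolate forms at C3 and neither O1 nor the configuration at C2 is put at risk.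

Step 11
Reactants: 16 (2S,3R)-6-methoxy-2-[2-(triethylsilyloxy)propan-2-yl]-4-(triisopropylsilyloxy)-2,3-dihydro-1-benzofuran-3-carboxylic acid
Product: 18 (2S)-6-methoxy-2-[2-(triethylsilyloxy)propan-2-yl]-4-(triisopropylsilyloxy)-2,3-dihydro-1-benzofuran, via thiohydroxamate ester 17 (not isolated)
Conditions: N-hydroxypyridine-2-thione, DCC, PhMe, 0 °C, dark; then t-BuSH, hν (visible), rt
Reagents that add atoms: none
Why: Barton reductive decarboxylation: N–O homolysis, loss of CO2 and hydrogen transfer from the thiol to the benzylic C3 radical. The radical p orbital is orthogonal to the C2–O1 bond within the ring, so beta-scission should not compete and C2 is untouched.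

Step 12
Reactants: 19 4-(tert-butyldimethylsilyloxy)benzaldehyde; 20 diethyl {2-[methoxy(methyl)amino]-2-oxoethyl}phosphonate
Product: 21 (E)-3-[4-(tert-butyldimethylsilyloxy)phenyl]-N-methoxy-N-methylprop-2-enamide
Conditions: NaH, THF, 0 °C → rt
Reagents that add atoms: none
Why: Horner–Wadsworth–Emmons olefination; the stabilised phosphonate anion should give the (E)-alkene through the thermodynamically preferred oxaphosphetane.

Step 13
Reactants: 18 (2S)-6-methoxy-2-[2-(triethylsilyloxy)propan-2-yl]-4-(triisopropylsilyloxy)-2,3-dihydro-1-benzofuran; 21 (E)-3-[4-(tert-butyldimethylsilyloxy)phenyl]-N-methoxy-N-methylprop-2-enamide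
Product: 24 (E)-3-[4-(tert-butyldimethylsilyloxy)phenyl]-1-[(2S)-6-methoxy-2-[2-(triethylsilyloxy)propan-2-yl]-4-(triisopropylsilyloxy)-2,3-dihydro-1-benzofuran-7-yl]prop-2-en-1-one, via C7 aryllithium 22 (not isolated), via tetrahedral lithium alkoxide 23 (not isolated)
Conditions: s-BuLi, TMEDA, THF, −78 → −40 °C; then 21, −78 → 0 °C; AcOH quench
Reagents that add atoms: none
Why: Directed ortho-metalation at C7, the only ring position flanked by two coordinating ether oxygens, while C5 is shielded by the bulky, non-coordinating silyl ether on O4. Weinreb ketone synthesis: the N-methoxy-N-methylamide gives a chelated adduct that collapses to the enone only on work-up, so a second addition is excluded and 1,2-addition is expected.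

Step 14
Reactants: 24 (E)-3-[4-(tert-butyldimethylsilyloxy)phenyl]-1-[(2S)-6-methoxy-2-[2-(triethylsilyloxy)propan-2-yl]-4-(triisopropylsilyloxy)-2,3-dihydro-1-benzofuran-7-yl]prop-2-en-1-one
Product: 25 (E)-1-[(2S)-4-hydroxy-2-(2-hydroxypropan-2-yl)-6-methoxy-2,3-dihydro-1-benzofuran-7-yl]-3-(4-hydroxyphenyl)prop-2-en-1-one
Conditions: Bu4NF, AcOH, THF, 0 °C → rt
Reagents that add atoms: none
Why: Fluoride-induced cleavage of the two aryl silyl ethers and the tertiary triethylsilyl ether; acetic acid buffers the phenoxides so that the enone is not exposed to strong base, and C2 is not involved.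

## Compound list

1 | 5-methoxybenzene-1,3-diol (5-methoxyresorcinol) | COc1cc(O)cc(O)c1 | starting material
2 | 1-methoxy-3,5-bis(methoxymethoxy)benzene | COCOc1cc(OC)cc(OCOC)c1 | intermediate
3 | ethyl glyoxylate (ethyl 2-oxoacetate) | CCOC(=O)C=O | starting material
4 | [4-methoxy-2,6-bis(methoxymethoxy)phenyl]lithium | COCOc1cc(OC)cc(OCOC)c1[Li] | intermediate
5 | ethyl 2-hydroxy-2-[4-methoxy-2,6-bis(methoxymethoxy)phenyl]acetate (racemic) | CCOC(=O)C(O)c1c(OCOC)cc(OC)cc1OCOC | intermediate
6 | 4-hydroxy-6-methoxy-1-benzofuran-2(3H)-one | COc1cc(O)c2CC(=O)Oc2c1 | intermediate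
7 | 6-methoxy-4-(triisopropylsilyloxy)-1-benzofuran-2(3H)-one | COc1cc(O[Si](C(C)C)(C(C)C)C(C)C)c2CC(=O)Oc2c1 | intermediate
8 | 2,2-dimethyloxirane | CC1(C)CO1 | starting material
9 | lithium 2-[2-hydroxy-4-methoxy-6-(triisopropylsilyloxy)phenyl]acetate | [Li+].[O-]C(=O)Cc1c(O)cc(OC)cc1O[Si](C(C)C)(C(C)C)C(C)C | intermediate
10 | 2-[2-(2-hydroxy-2-methylpropoxy)-4-methoxy-6-(triisopropylsilyloxy)phenyl]acetic acid | OC(=O)Cc1c(OCC(C)(C)O)cc(OC)cc1O[Si](C(C)C)(C(C)C)C(C)C | intermediate
11 | 2,2,2-trichloroethanol | OCC(Cl)(Cl)Cl | starting material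
12 | 2,2,2-trichloroethyl 2-[2-(2-hydroxy-2-methylpropoxy)-4-methoxy-6-(triisopropylsilyloxy)phenyl]acetate | COc1cc(OCC(C)(C)O)c(CC(=O)OCC(Cl)(Cl)Cl)c(O[Si](C(C)C)(C(C)C)C(C)C)c1 | intermediate
13 | 2,2,2-trichloroethyl 2-[4-methoxy-2-(2-methyl-2-triethylsilyloxypropoxy)-6-(triisopropylsilyloxy)phenyl]acetate | COc1cc(OCC(C)(C)O[Si](CC)(CC)CC)c(CC(=O)OCC(Cl)(Cl)Cl)c(O[Si](C(C)C)(C(C)C)C(C)C)c1 | intermediate
14 | 2,2,2-trichloroethyl 2-diazo-2-[4-methoxy-2-(2-methyl-2-triethylsilyloxypropoxy)-6-(triisopropylsilyloxy)phenyl]acetate | COc1cc(OCC(C)(C)O[Si](CC)(CC)CC)c(C(=[N+]=[N-])C(=O)OCC(Cl)(Cl)Cl)c(O[Si](C(C)C)(C(C)C)C(C)C)c1 | intermediate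
15 | 2,2,2-trichloroethyl (2S,3R)-6-methoxy-2-[2-(triethylsilyloxy)propan-2-yl]-4-(triisopropylsilyloxy)-2,3-dihydro-1-benzofuran-3-carboxylate | COc1cc(O[Si](C(C)C)(C(C)C)C(C)C)c2c(c1)O[C@H](C(C)(C)O[Si](CC)(CC)CC)[C@@H]2C(=O)OCC(Cl)(Cl)Cl | intermediate
16 | (2S,3R)-6-methoxy-2-[2-(triethylsilyloxy)propan-2-yl]-4-(triisopropylsilyloxy)-2,3-dihydro-1-benzofuran-3-carboxylic acid | COc1cc(O[Si](C(C)C)(C(C)C)C(C)C)c2c(c1)O[C@H](C(C)(C)O[Si](CC)(CC)CC)[C@@H]2C(=O)O | intermediate
17 | 2-thioxopyridin-1(2H)-yl (2S,3R)-6-methoxy-2-[2-(triethylsilyloxy)propan-2-yl]-4-(triisopropylsilyloxy)-2,3-dihydro-1-benzofuran-3-carboxylate | COc1cc(O[Si](C(C)C)(C(C)C)C(C)C)c2c(c1)O[C@H](C(C)(C)O[Si](CC)(CC)CC)[C@@H]2C(=O)ON1C=CC=CC1=S | intermediate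
18 | (2S)-6-methoxy-2-[2-(triethylsilyloxy)propan-2-yl]-4-(triisopropylsilyloxy)-2,3-dihydro-1-benzofuran | COc1cc(O[Si](C(C)C)(C(C)C)C(C)C)c2c(c1)O[C@H](C(C)(C)O[Si](CC)(CC)CC)C2 | intermediate
19 | 4-(tert-butyldimethylsilyloxy)benzaldehyde | CC(C)(C)[Si](C)(C)Oc1ccc(C=O)cc1 | starting material
20 | diethyl {2-[methoxy(methyl)amino]-2-oxoethyl}phosphonate | CCOP(=O)(CC(=O)N(C)OC)OCC | starting material
21 | (E)-3-[4-(tert-butyldimethylsilyloxy)phenyl]-N-methoxy-N-methylprop-2-enamide | CON(C)C(=O)/C=C/c1ccc(O[Si](C)(C)C(C)(C)C)cc1 | intermediate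
22 | [(2S)-6-methoxy-2-[2-(triethylsilyloxy)propan-2-yl]-4-(triisopropylsilyloxy)-2,3-dihydro-1-benzofuran-7-yl]lithium | COc1cc(O[Si](C(C)C)(C(C)C)C(C)C)c2c(c1[Li])O[C@H](C(C)(C)O[Si](CC)(CC)CC)C2 | intermediate
23 | lithium alkoxide of (E)-3-[4-(tert-butyldimethylsilyloxy)phenyl]-1-[methoxy(methyl)amino]-1-[(2S)-6-methoxy-2-[2-(triethylsilyloxy)propan-2-yl]-4-(triisopropylsilyloxy)-2,3-dihydro-1-benzofuran-7-yl]prop-2-en-1-ol (mixture at the new carbon) | COc1cc(O[Si](C(C)C)(C(C)C)C(C)C)c2c(c1C(O[Li])(N(C)OC)/C=C/c1ccc(O[Si](C)(C)C(C)(C)C)cc1)O[C@H](C(C)(C)O[Si](CC)(CC)CC)C2 | intermediate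
24 | (E)-3-[4-(tert-butyldimethylsilyloxy)phenyl]-1-[(2S)-6-methoxy-2-[2-(triethylsilyloxy)propan-2-yl]-4-(triisopropylsilyloxy)-2,3-dihydro-1-benzofuran-7-yl]prop-2-en-1-one | COc1cc(O[Si](C(C)C)(C(C)C)C(C)C)c2c(c1C(=O)/C=C/c1ccc(O[Si](C)(C)C(C)(C)C)cc1)O[C@H](C(C)(C)O[Si](CC)(CC)CC)C2 | intermediate
25 | (E)-1-[(2S)-4-hydroxy-2-(2-hydroxypropan-2-yl)-6-methoxy-2,3-dihydro-1-benzofuran-7-yl]-3-(4-hydroxyphenyl)prop-2-en-1-one | COc1cc(O)c2c(c1C(=O)/C=C/c1ccc(O)cc1)O[C@H](C(C)(C)O)C2 | target

## Step count and least certain steps

Total step count: 14. Longest linear sequence: 13 steps (steps 1 to 11, 13 and 14, from 1 to 25).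

**Step 9 (key step).** What may go wrong: weak discrimination between the two enantiotopic hydrogens of a non-benzylic O–CH2 that sits next to a quaternary carbon; slow insertion that lets carbene dimerisation or insertion into silicon-bound alkyl C–H bonds compete; and erosion of the ee at C2 after decarboxylation if a minor trans isomer has the opposite C2 configuration. Fallback, from 2 back to 18, with the stereocentre made by asymmetric epoxidation: lithiation of 2 as in step 2, transmetalation with CuBr·SMe2 and alkylation with 1-bromo-3-methylbut-2-ene would give 1-methoxy-3,5-bis(methoxymethoxy)-2-(3-methylbut-2-en-1-yl)benzene F1. HCl in MeOH would free 5-methoxy-2-(3-methylbut-2-en-1-yl)benzene-1,3-diol F2, and TIPSOTf with 2,6-lutidine would give its bis(triisopropylsilyl) ether F3. Shi epoxidation (fructose-derived ketone catalyst, KHSO5, buffered MeCN–H2O, enantiomer of the catalyst chosen for the R epoxide) would give the (2R)-3,3-dimethyloxiran-2-ylmethyl arene F4. Bu4NF would unmask the phenoxides, one of which opens the epoxide 5-exo at the secondary carbon with inversion to give (2S)-2-(2-hydroxypropan-2-yl)-6-methoxy-2,3-dihydro-1-benzofuran-4-ol F5. Selective phenol silylation (TIPSCl, imidazole) would give 2-[(2S)-6-methoxy-4-(triisopropylsilyloxy)-2,3-dihydro-1-benzofuran-2-yl]propan-2-ol F6, and TESOTf with 2,6-lutidine would give 18.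

**Step 3.** What may go wrong: acid-induced loss of the two-carbon unit from the very electron-rich ring (retro-Friedel–Crafts), self-alkylation of another ring by the benzylic cation, or ring hydroxymethylation by acetal fragments. Fallback, from 5 back to 6, with the deoxygenation moved to a neutral electron-transfer step: acetylation (Ac2O, pyridine) would give ethyl 2-acetoxy-2-[4-methoxy-2,6-bis(methoxymethoxy)phenyl]acetate F7. SmI2 in THF–MeOH would reduce off the acetoxy group to give ethyl 2-[4-methoxy-2,6-bis(methoxymethoxy)phenyl]acetate F8. TFA with Et3SiH as cation scavenger, followed by warming in PhMe with TsOH, would then remove the acetals and close the lactone 6.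

**Step 5.** What may go wrong: loss or migration of the aryl silyl ether under the basic conditions, and competing alkylation of the carboxylate by the epoxide. Fallback, from 7 back to 10, forming the ether under neutral conditions and the tertiary alcohol by hydration: methanolysis (MeOH, DMAP cat.) would give methyl 2-[2-hydroxy-4-methoxy-6-(triisopropylsilyloxy)phenyl]acetate F9. Mitsunobu etherification with 2-methylprop-2-en-1-ol (PPh3, DIAD) would give methyl 2-[4-methoxy-2-(2-methylprop-2-en-1-yloxy)-6-(triisopropylsilyloxy)phenyl]acetate F10. Mukaiyama hydration (Co(acac)2, PhSiH3, O2) would give methyl 2-[2-(2-hydroxy-2-methylpropoxy)-4-methoxy-6-(triisopropylsilyloxy)phenyl]acetate F11, and brief saponification (LiOH, THF–H2O, 0 °C) would give 10.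

**Step 11.** What may go wrong: recombination of the stabilised benzylic radical with the pyridylthio fragment in place of hydrogen abstraction, and premature thermal decomposition of the thiohydroxamate ester. Fallback, from 16 directly to 18: photoredox hydrodecarboxylation of the free acid (9-mesityl-10-methylacridinium tetrafluoroborate, PhSSPh cat., 2,6-lutidine, trifluoroethanol, blue light), in which the carboxylate is oxidised and the C3 radical is reduced by thiophenol; no new compound is made (F0).

**Step 13.** What may go wrong: incomplete or misdirected lithiation, and conjugate addition or poor acyl transfer when the hindered aryllithium meets the unsaturated amide. Fallback, from 18 and 21 back to 24, by addition to an aldehyde and oxidation: i-Bu2AlH would reduce 21 to (E)-3-[4-(tert-butyldimethylsilyloxy)phenyl]prop-2-enal F12. Addition of 22 (made from 18 as in step 13) to F12 would give (E)-3-[4-(tert-butyldimethylsilyloxy)phenyl]-1-[(2S)-6-methoxy-2-[2-(triethylsilyloxy)propan-2-yl]-4-(triisopropylsilyloxy)-2,3-dihydro-1-benzofuran-7-yl]prop-2-en-1-ol F13 as a mixture at the carbinol carbon, and MnO2 in CH2Cl2 would oxidise it to 24.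

## Further compounds

F1 | step 9 | 1-methoxy-3,5-bis(methoxymethoxy)-2-(3-methylbut-2-en-1-yl)benzene | COCOc1cc(OC)cc(OCOC)c1CC=C(C)C
F2 | step 9 | 5-methoxy-2-(3-methylbut-2-en-1-yl)benzene-1,3-diol | COc1cc(O)c(CC=C(C)C)c(O)c1
F3 | step 9 | 5-methoxy-2-(3-methylbut-2-en-1-yl)-1,3-bis(triisopropylsilyloxy)benzene | COc1cc(O[Si](C(C)C)(C(C)C)C(C)C)c(CC=C(C)C)c(O[Si](C(C)C)(C(C)C)C(C)C)c1
F4 | step 9 | 2-{[(2R)-3,3-dimethyloxiran-2-yl]methyl}-5-methoxy-1,3-bis(triisopropylsilyloxy)benzene | COc1cc(O[Si](C(C)C)(C(C)C)C(C)C)c(C[C@H]2OC2(C)C)c(O[Si](C(C)C)(C(C)C)C(C)C)c1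
F5 | step 9 | (2S)-2-(2-hydroxypropan-2-yl)-6-methoxy-2,3-dihydro-1-benzofuran-4-ol | COc1cc(O)c2c(c1)O[C@H](C(C)(C)O)C2
F6 | step 9 | 2-[(2S)-6-methoxy-4-(triisopropylsilyloxy)-2,3-dihydro-1-benzofuran-2-yl]propan-2-ol | COc1cc(O[Si](C(C)C)(C(C)C)C(C)C)c2c(c1)O[C@H](C(C)(C)O)C2
F7 | step 3 | ethyl 2-acetoxy-2-[4-methoxy-2,6-bis(methoxymethoxy)phenyl]acetate (racemic) | CCOC(=O)C(OC(C)=O)c1c(OCOC)cc(OC)cc1OCOC
F8 | step 3 | ethyl 2-[4-methoxy-2,6-bis(methoxymethoxy)phenyl]acetate | CCOC(=O)Cc1c(OCOC)cc(OC)cc1OCOC
F9 | step 5 | methyl 2-[2-hydroxy-4-methoxy-6-(triisopropylsilyloxy)phenyl]acetate | COC(=O)Cc1c(O)cc(OC)cc1O[Si](C(C)C)(C(C)C)C(C)C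
F10 | step 5 | methyl 2-[4-methoxy-2-(2-methylprop-2-en-1-yloxy)-6-(triisopropylsilyloxy)phenyl]acetate | COC(=O)Cc1c(OCC(C)=C)cc(OC)cc1O[Si](C(C)C)(C(C)C)C(C)C
F11 | step 5 | methyl 2-[2-(2-hydroxy-2-methylpropoxy)-4-methoxy-6-(triisopropylsilyloxy)phenyl]acetate | COC(=O)Cc1c(OCC(C)(C)O)cc(OC)cc1O[Si](C(C)C)(C(C)C)C(C)C
F0 | step 11 | none | none
F12 | step 13 | (E)-3-[4-(tert-butyldimethylsilyloxy)phenyl]prop-2-enal | O=C/C=C/c1ccc(O[Si](C)(C)C(C)(C)C)cc1
F13 | step 13 | (E)-3-[4-(tert-butyldimethylsilyloxy)phenyl]-1-[(2S)-6-methoxy-2-[2-(triethylsilyloxy)propan-2-yl]-4-(triisopropylsilyloxy)-2,3-dihydro-1-benzofuran-7-yl]prop-2-en-1-ol (mixture at the carbinol carbon) | COc1cc(O[Si](C(C)C)(C(C)C)C(C)C)c2c(c1C(O)/C=C/c1ccc(O[Si](C)(C)C(C)(C)C)cc1)O[C@H](C(C)(C)O[Si](CC)(CC)CC)C2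
A1 | alternative 1 | 3-methoxycyclobut-2-en-1-one | COC1=CC(=O)C1
A2 | alternative 1 | triisopropyl({3-[(4R)-2,2,5,5-tetramethyl-1,3-dioxolan-4-yl]prop-1-yn-1-yl}oxy)silane | CC(C)[Si](OC#CC[C@H]1OC(C)(C)OC1(C)C)(C(C)C)C(C)C
A3 | alternative 1 | 5-methoxy-2-{[(4R)-2,2,5,5-tetramethyl-1,3-dioxolan-4-yl]methyl}-3-(triisopropylsilyloxy)phenol | COc1cc(O)c(C[C@H]2OC(C)(C)OC2(C)C)c(O[Si](C(C)C)(C(C)C)C(C)C)c1
A4 | alternative 2 | (5R)-3-{(2E,6E)-7-[4-(tert-butyldimethylsilyloxy)phenyl]-3-methoxy-5-oxohepta-2,6-dienoyl}-5-[2-(triethylsilyloxy)propan-2-yl]oxolan-2-one | O=C1O[C@@H](C(C)(C)O[Si](CC)(CC)CC)CC1C(=O)/C=C(/OC)CC(=O)/C=C/c1ccc(O[Si](C)(C)C(C)(C)C)cc1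
A5 | alternative 2 | (E)-3-[4-(tert-butyldimethylsilyloxy)phenyl]-1-{2,4-dihydroxy-3-[(2R)-2-hydroxy-3-methyl-3-(triethylsilyloxy)butyl]-6-methoxyphenyl}prop-2-en-1-one | COc1cc(O)c(C[C@@H](O)C(C)(C)O[Si](CC)(CC)CC)c(O)c1C(=O)/C=C/c1ccc(O[Si](C)(C)C(C)(C)C)cc1
A6 | alternative 3 | xanthohumol, (E)-1-[2,4-dihydroxy-6-methoxy-3-(3-methylbut-2-en-1-yl)phenyl]-3-(4-hydroxyphenyl)prop-2-en-1-one | COc1cc(O)c(CC=C(C)C)c(O)c1C(=O)/C=C/c1ccc(O)cc1
A7 | alternative 3 | (E)-1-[2-hydroxy-6-methoxy-4-(methoxymethoxy)-3-(3-methylbut-2-en-1-yl)phenyl]-3-[4-(methoxymethoxy)phenyl]prop-2-en-1-one | COCOc1ccc(/C=C/C(=O)c2c(OC)cc(OCOC)c(CC=C(C)C)c2O)cc1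
A8 | alternative 3 | (E)-1-[3-{[(2R)-3,3-dimethyloxiran-2-yl]methyl}-2-hydroxy-6-methoxy-4-(methoxymethoxy)phenyl]-3-[4-(methoxymethoxy)phenyl]prop-2-en-1-one | COCOc1ccc(/C=C/C(=O)c2c(OC)cc(OCOC)c(C[C@H]3OC3(C)C)c2O)cc1
A9 | alternative 3 | (E)-1-[(2S)-2-(2-hydroxypropan-2-yl)-6-methoxy-4-(methoxymethoxy)-2,3-dihydro-1-benzofuran-7-yl]-3-[4-(methoxymethoxy)phenyl]prop-2-en-1-one | COCOc1ccc(/C=C/C(=O)c2c(OC)cc(OCOC)c3c2O[C@H](C(C)(C)O)C3)cc1
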